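**Retrosynthetic overview**
1. The target is the centrosymmetric α-truxillic (r-1,c-2,t-3,t-4) cyclobutane with two N-acyl-5,6-dihydropyridin-2(1H)-one arms. Each lactam ring is cut at N1–C6 and at C3=C4, which frees C4–C5–C6 as acrolein and leaves an acyclic N–H imide whose C3 is a stabilised phosphorane.
2. Enabling feature: N1 of each lactam ring is an imide nitrogen between ring C2=O and the exocyclic cyclobutyl C=O, so its N–H form is an acidic, soft N-nucleophile. C3 lies α to C2=O, so it can be an ylide. C6–C5–C4 is the enal pattern (C6 = β-carbon, C4 = CHO). The inversion centre makes both arms identical, so both rings can close in one flask.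
3. The bis-ylide comes from the α-truxillic diamide by N-chloroacetylation, PPh3 quaternisation and mild deprotonation.
4. The cyclobutane and all four stereocentres come from the biomimetic head-to-tail [2+2] photodimerisation of crystalline (E)-3,4-dimethoxycinnamic acid.
5. Ring order: cyclobutane first (step 1), both dihydropyridinone rings last and together (step 5).

Key step: step 5

Assumption: crystals of 1 grown from ethanol are taken to have the α-type packing (antiparallel, head-to-tail pairs across an inversion centre, alkene separation under about 4.2 Å), so the topochemical dimer is the α-truxillic isomer.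

**Step 1**
Reactants: 1 (E)-3,4-dimethoxycinnamic acid (two molecules)
Product: 2 (1α,2α,3β,4β)-2,4-bis(3,4-dimethoxyphenyl)cyclobutane-1,3-dicarboxylic acid (3,3',4,4'-tetramethoxy-α-truxillic acid; centrosymmetric, achiral)
Conditions: ground crystals (from EtOH) stirred as a suspension in H2O, hν (λ ≥ 300 nm, Pyrex, Hg lamp or 365 nm LED), rt; residual 1 washed out with Et2O
Reagents that add atoms: none
Why: Topochemical [2+2] photocycloaddition in which two antiparallel E-alkenes related by a crystal inversion centre join suprafacially, so the E geometry fixes each aryl/carboxyl pair trans and the inversion centre fixes the r-1,c-2,t-3,t-4 arrangement of all four stereocentres.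

**Step 2**
Reactants: 2 tetramethoxy-α-truxillic acid
Product: 4 (1α,2α,3β,4β)-2,4-bis(3,4-dimethoxyphenyl)cyclobutane-1,3-dicarboxamide, via diacid dichloride 3 (not isolated)
Conditions: (COCl)2, cat. DMF, CH2Cl2, 0 °C → rt, evaporate; NH3 (dioxane solution, excess), THF, 0 °C
Reagents that add atoms: ammonia, N; oxalyl chloride, O=C(Cl)C(=O)Cl (its chlorine stands only in 3)
Why: Vilsmeier-catalysed acid chloride formation followed by ammonolysis is standard for truxillic acids, and with no base stronger than ammonia at 0 °C neither ketene formation nor epimerisation at the α-carbons is expected.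

**Step 3**
Reactants: 4 α-truxillic diamide; 5 chloroacetyl chloride
Product: 6 (1α,2α,3β,4β)-N,N'-bis(chloroacetyl)-2,4-bis(3,4-dimethoxyphenyl)cyclobutane-1,3-dicarboxamide
Conditions: 5 (6 equiv), toluene, 100–105 °C, N2 sweep; excess 5 distilled off, trituration
Reagents that add atoms: none
Why: This is the classical base-free thermal N-acylation of a primary carboxamide with chloroacetyl chloride (O-acylation, then 1,3-acyl shift), which is driven by loss of HCl gas and stops at the diacylamine because the imide N–H is no longer nucleophilic.

**Step 4**
Reactants: 6 bis(N-chloroacetyl) imide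
Product: 8 (1α,2α,3β,4β)-2,4-bis(3,4-dimethoxyphenyl)-N,N'-bis[(triphenyl-λ5-phosphanylidene)acetyl]cyclobutane-1,3-dicarboxamide (bis-ylide), via bis-phosphonium dichloride 7 (not isolated)
Conditions: PPh3 (2.2 equiv), MeCN, 80 °C; Et3N (2.5 equiv), CH2Cl2, rt, H2O wash, crystallisation
Reagents that add atoms: triphenylphosphine, c1ccc(cc1)P(c1ccccc1)c1ccccc1
Why: SN2 quaternisation of PPh3 by the activated α-chloro imide, then deprotonation of the very acidic P+–CH2–C=O by Et3N, is the standard preparation of a carbonyl-stabilised Wittig reagent and should give a neutral, bench-stable solid.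

**Step 5**
Reactants: 8 bis-ylide; 9 acrolein (two molecules are incorporated)
Product: 12 target, (1α,2α,3β,4β)-1,1'-{[2,4-bis(3,4-dimethoxyphenyl)cyclobutane-1,3-diyl]dicarbonyl}bis(5,6-dihydropyridin-2(1H)-one), via bis(3-oxopropyl) bis-ylide 10 (not isolated), via mono-annulated aldehyde ylide 11 (not isolated)
Conditions: KOt-Bu (0.2 equiv), THF (0.05 M), −20 °C; 9 (3 equiv, BHT-stabilised, dropwise), −20 → 0 °C; AcOH (0.25 equiv), then 40 °C
Reagents that add atoms: none
Why: Proposed new method: catalytic KOt-Bu removes the only acidic proton of 8, an imide N–H, the potassium imidate adds through nitrogen to the β-carbon of acrolein (aza-Michael addition, N1–C6 bond), and the aldehyde enolate is reprotonated by the next N–H so that the base turns over and both arms reach 10; each neutral ylide carbon C3 then attacks the aldehyde C4 tethered to its own nitrogen and the oxaphosphetane collapses to the C3=C4 bond and Ph3P=O, giving 11 and then 12. The closest known reaction types are the base-catalysed conjugate addition of cyclic imides to acrolein, the Michael addition/intramolecular Wittig [3+3] annulation of ylide-bearing carbon pronucleophiles with enals, and the heteroatom addition/intramolecular Wittig annulations of vinylphosphonium salts; new is the use of an acyclic N–H imide phosphorane as a 1,3-N,C-bis-nucleophile. Each of the two dihydropyridinone rings closes by a 6-(enolendo)-exo-trig attack of C3 on the C4 carbonyl group, and the six-membered ring admits only the cis-fused oxaphosphetane, so the endocyclic Z-alkene is the only possible geometry. No stereocentre is created, and the four cyclobutane stereocentres from step 1 should stay untouched because the base is substoichiometric, sits on nitrogen, and is neutralised with AcOH before the base-free Wittig closure is driven at 40 °C. The step needs nitrogen to react before carbon (no Wittig olefination and no C-Michael addition of free acrolein), and the substrate secures this because carbon is stored as a neutral, imide-delocalised phosphorane without any C–H acidity while nitrogen reacts as an anion, which is why the ylide is preferred to a phosphonate whose CH2 would compete with N–H for the base. After N-alkylation the olefination is intramolecular, so it should outrun attack on the small excess of acrolein, on the second arm, or on another molecule at 0.05 M.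

**Compound list**
1 | (E)-3,4-dimethoxycinnamic acid | COc1ccc(/C=C/C(=O)O)cc1OC | starting material
2 | (1α,2α,3β,4β)-2,4-bis(3,4-dimethoxyphenyl)cyclobutane-1,3-dicarboxylic acid | COc1ccc([C@H]2[C@H](C(=O)O)[C@H](c3ccc(OC)c(OC)c3)[C@H]2C(=O)O)cc1OC | intermediate
3 | corresponding cyclobutane-1,3-dicarbonyl dichloride (not isolated) | COc1ccc([C@H]2[C@H](C(=O)Cl)[C@H](c3ccc(OC)c(OC)c3)[C@H]2C(=O)Cl)cc1OC | intermediate
4 | corresponding cyclobutane-1,3-dicarboxamide | COc1ccc([C@H]2[C@H](C(N)=O)[C@H](c3ccc(OC)c(OC)c3)[C@H]2C(N)=O)cc1OC | intermediate
5 | chloroacetyl chloride | O=C(Cl)CCl | starting material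
6 | N,N'-bis(chloroacetyl) dicarboxamide | COc1ccc([C@H]2[C@H](C(=O)NC(=O)CCl)[C@H](c3ccc(OC)c(OC)c3)[C@H]2C(=O)NC(=O)CCl)cc1OC | intermediate
7 | bis(triphenylphosphonium) dichloride of 6 (not isolated) | COc1ccc([C@H]2[C@H](C(=O)NC(=O)C[P+](c3ccccc3)(c3ccccc3)c3ccccc3)[C@H](c3ccc(OC)c(OC)c3)[C@H]2C(=O)NC(=O)C[P+](c2ccccc2)(c2ccccc2)c2ccccc2)cc1OC.[Cl-].[Cl-] | intermediate
8 | N,N'-bis[(triphenylphosphoranylidene)acetyl] dicarboxamide (bis-ylide) | COc1ccc([C@H]2[C@H](C(=O)NC(=O)C=P(c3ccccc3)(c3ccccc3)c3ccccc3)[C@H](c3ccc(OC)c(OC)c3)[C@H]2C(=O)NC(=O)C=P(c2ccccc2)(c2ccccc2)c2ccccc2)cc1OC | intermediate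
9 | acrolein (prop-2-enal) | C=CC=O | starting material
10 | N,N'-bis(3-oxopropyl) derivative of 8 (not isolated) | COc1ccc([C@H]2[C@H](C(=O)N(CCC=O)C(=O)C=P(c3ccccc3)(c3ccccc3)c3ccccc3)[C@H](c3ccc(OC)c(OC)c3)[C@H]2C(=O)N(CCC=O)C(=O)C=P(c2ccccc2)(c2ccccc2)c2ccccc2)cc1OC | intermediate
11 | mono-annulated compound: one dihydropyridinone ring closed, other arm still N-(3-oxopropyl) ylide (not isolated; racemic, one enantiomer drawn) | COc1ccc([C@H]2[C@H](C(=O)N3CCC=CC3=O)[C@H](c3ccc(OC)c(OC)c3)[C@H]2C(=O)N(CCC=O)C(=O)C=P(c2ccccc2)(c2ccccc2)c2ccccc2)cc1OC | intermediate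
12 | CNP0199212.1 (centrosymmetric, achiral) | COc1ccc([C@H]2[C@H](C(=O)N3CCC=CC3=O)[C@H](c3ccc(OC)c(OC)c3)[C@H]2C(=O)N2CCC=CC2=O)cc1OC | target

**Total step count:** 5. **Longest linear sequence:** 5.

**Steps most likely to fail**

1. Step 5 (Proposed new method).
 - What may go wrong: olefination of free acrolein by the ylide carbon before nitrogen has added, base-initiated polymerisation of acrolein, or reversal of the aza-Michael addition on warming.
 - Fallback (known chemistry): it sets out from diacid 2, which is converted into dichloride 3 as in step 2 and freed from volatiles. Purchased 5,6-dihydropyridin-2(1H)-one (O=C1C=CCCN1, 2.2 equiv) is lithiated (n-BuLi, THF, −78 °C) and N-acylated on both sides by 3. This is the standard assembly of N-acyl dihydropyridinone imides. It comes back to the route at 12 and makes no compound outside the list (F0).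

2. Step 3.
 - What may go wrong: dehydration of the primary amide groups to nitriles by the acid chloride, or stalled acylation of a poorly soluble diamide.
 - Fallback: it sets out from diacid 2 and avoids the primary amide altogether. Purchased chloroacetyl isocyanate (O=C=NC(=O)CCl, 2.4 equiv, cat. Et3N, THF, rt → 60 °C) adds both carboxylic acid groups to give the bis(carbamic–carboxylic mixed anhydride) F1. F1 loses CO2 with O→N acyl transfer (the decarboxylative acid/acyl isocyanate condensation) and comes back to the route at 6.

3. Step 1.
 - What may go wrong: crystallisation in a photostable or head-to-head polymorph, loss of lattice order that stalls conversion, or E/Z isomerisation in amorphous regions.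
 - Fallback: it sets out from 1 and moves the dimerisation into solution. Fischer esterification (MeOH, cat. H2SO4, reflux) gives methyl (E)-3,4-dimethoxycinnamate F2. Irradiation of F2 in CH2Cl2 with BF3·OEt2 uses the Lewis-acid-promoted photodimerisation of cinnamic esters, which favours the head-to-tail α-truxillate, and should give dimethyl 3,3',4,4'-tetramethoxy-α-truxillate F3. Acid hydrolysis (aq. HCl, dioxane, reflux; no base, to avoid epimerisation) comes back to the route at 2.

**Further compounds**
F0 | step 5 | none | none
F1 | step 3 | bis(N-chloroacetylcarbamic–carboxylic mixed anhydride) of 2 | COc1ccc([C@H]2[C@H](C(=O)OC(=O)NC(=O)CCl)[C@H](c3ccc(OC)c(OC)c3)[C@H]2C(=O)OC(=O)NC(=O)CCl)cc1OC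
F2 | step 1 | methyl (E)-3,4-dimethoxycinnamate | COc1ccc(/C=C/C(=O)OC)cc1OC
F3 | step 1 | dimethyl (1α,2α,3β,4β)-2,4-bis(3,4-dimethoxyphenyl)cyclobutane-1,3-dicarboxylate | COc1ccc([C@H]2[C@H](C(=O)OC)[C@H](c3ccc(OC)c(OC)c3)[C@H]2C(=O)OC)cc1OC
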